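**Assumption:** the SMILES is taken literally, i.e. (1R,2S,5S,6S,10R) with all three stereodefined alkenes E. Target spiro[4.5]decane locants are used for every spirocyclic intermediate: C1 carbinol carbon of the five-membered ring, C2 side-chain carbon, C5 spiro atom, C6 the C(OH)CH3 carbon, C9 keto/ylidene carbon, C10 the carbon carrying the three-carbon arm.

**Retrosynthetic overview**
1. Target ⇐ one global i-Bu2AlH reduction of a tetraenal / Weinreb enamide / bridging seven-membered lactone; side chain ⇐ aldehyde + dienal condensation (dienal ⇐ sulcatone enol triflate + acrolein, Heck).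
2. C9 alkylidene ⇐ HWE on the ketone; C10 arm ⇐ intramolecular Michael of the C9 ketone onto an acrylate hung on O1 (the lactone tether sets and locks C10).
3. C1–OH ⇐ reduction directed by C6–OH; C2 ⇐ enolate allylation.
4. Spiro centre C5 and C6(OH)CH3 ⇐ semipinacol ring expansion of an epoxy cyclobutanol ⇐ catalytic asymmetric, OH-directed epoxidation that desymmetrises an achiral 1,4-cyclohexadiene.
5. That diene ⇐ Birch dearomatisation of 1-(5-methoxy-2-methylphenyl)cyclobutanol ⇐ 2-bromo-4-methoxytoluene + cyclobutanone. Ring order: six-membered ring (from the arene), then five-membered ring (cyclobutane → cyclopentanone), then the temporary seven-membered lactone.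

**Step 1**
Reactants: 1 2-bromo-4-methoxy-1-methylbenzene; 2 cyclobutanone
Product: 4 1-(5-methoxy-2-methylphenyl)cyclobutan-1-ol, via (5-methoxy-2-methylphenyl)lithium 3 (not isolated)
Conditions: n-BuLi, THF, −78 °C; then 2, −78 to 0 °C; aq. NH4Cl
Reagents that add atoms: none
Why: Bromine–lithium exchange followed by 1,2-addition of the aryllithium to the strained ketone (organolithium carbonyl addition) joins the future six-membered ring to the four-membered ring that will later expand; no stereocentre is formed.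

**Step 2**
Reactants: 4 1-(5-methoxy-2-methylphenyl)cyclobutan-1-ol
Product: 5 1-(5-methoxy-2-methylcyclohexa-1,4-dien-1-yl)cyclobutan-1-ol
Conditions: n-BuLi (1 equiv), THF, −78 °C; Li, NH3(l), t-BuOH, −78 to −40 °C; isoprene, then NH4Cl
Reagents that add atoms: none
Why: Birch reduction of the anisole ring, with the benzylic oxygen held as its lithium alkoxide to suppress C–O hydrogenolysis, protonates the two ring CH positions ortho and meta to OMe, leaving both alkyl-bearing carbons on one tetrasubstituted alkene and OMe on the other, so the product is an achiral, mirror-symmetric 1,4-diene.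

**Step 3**
Reactants: 5 1-(5-methoxy-2-methylcyclohexa-1,4-dien-1-yl)cyclobutan-1-ol
Product: 6 1-[(1S,6S)-3-methoxy-6-methyl-7-oxabicyclo[4.1.0]hept-3-en-1-yl]cyclobutan-1-ol
Conditions: Hf(Ot-Bu)4 (10 mol %), trans-N,N′-dihydroxy-N,N′-bis(2,2-diphenylacetyl)cyclohexane-1,2-diamine (12 mol %; enantiomer giving the (1S,6S)-epoxide), cumene hydroperoxide, MgO, toluene, 0 °C
Reagents that add atoms: cumene hydroperoxide, CC(C)(OO)c1ccccc1
Why: Hydroxyl-directed catalytic asymmetric epoxidation (tetravalent hafnium with a bis-hydroxamic acid ligand) oxidises only the alkene allylic to the bound tertiary alkoxide, and the chiral ligand selects one of its two enantiotopic faces, which desymmetrises 5 and sets the future C5 and C6 in one event.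

**Step 4**
Reactants: 6 1-[(1S,6S)-3-methoxy-6-methyl-7-oxabicyclo[4.1.0]hept-3-en-1-yl]cyclobutan-1-ol
Product: 7 (5R,6S)-6-hydroxy-9-methoxy-6-methylspiro[4.5]dec-8-en-1-one
Conditions: BF3·OEt2 (0.3 equiv), CH2Cl2, −78 °C; Et3N quench
Reagents that add atoms: none
Why: Semipinacol ring expansion of the 2,3-epoxy cyclobutanol, driven by release of cyclobutane strain, in which a ring CH2 migrates to C5 anti to the breaking epoxide C–O bond, so C6–OH ends cis to the new ketone carbon C1 and the epoxide chirality is transferred stereospecifically to the spiro centre.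

**Step 5**
Reactants: 7 (5R,6S)-6-hydroxy-9-methoxy-6-methylspiro[4.5]dec-8-en-1-one
Product: 8 (2S,5R,6S)-6-hydroxy-9-methoxy-6-methyl-2-(prop-2-en-1-yl)spiro[4.5]dec-8-en-1-one
Conditions: LiN(i-Pr)2 (2.2 equiv), THF, −78 °C; allyl bromide, −78 to −45 °C; aq. NH4Cl
Reagents that add atoms: allyl bromide, C=CCBr
Why: Enolate alkylation of the alkoxide–enolate dianion, where the enol ether masks the second ketone so C2 is the only enolisable site and enolate formation blocks retro-aldol; allyl bromide is expected to enter C2 on the face syn to C10H2, away from C6 and its lithium alkoxide.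

**Step 6**
Reactants: 8 (2S,5R,6S)-6-hydroxy-9-methoxy-6-methyl-2-(prop-2-en-1-yl)spiro[4.5]dec-8-en-1-one
Product: 10 (1R,2S,5S,6S)-1,6-dihydroxy-6-methyl-2-(prop-2-en-1-yl)spiro[4.5]decan-9-one, via diol enol ether 9 (not isolated)
Conditions: Me4NBH(OAc)3, MeCN–AcOH (1:1), −30 °C; then 1 M aq. HCl, THF, 0 °C
Reagents that add atoms: water, O
Why: Evans–Saksena reduction, in which the C6 tertiary alcohol binds the triacetoxyborohydride and delivers hydride intramolecularly to the face of C1=O on which it sits, gives the 1,6-anti diol with C1–OH cis to the C2 allyl group, and the acidic work-up hydrolyses the methyl enol ether to the C9 ketone.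

**Step 7**
Reactants: 10 (1R,2S,5S,6S)-1,6-dihydroxy-6-methyl-2-(prop-2-en-1-yl)spiro[4.5]decan-9-one
Product: 11 (1R,2S,5S,6S)-6-hydroxy-6-methyl-9-oxo-2-(prop-2-en-1-yl)spiro[4.5]decan-1-yl prop-2-enoate
Conditions: acryloyl chloride, Et3N, DMAP (5 mol %), CH2Cl2, −40 to 0 °C
Reagents that add atoms: acryloyl chloride, C=CC(=O)Cl
Why: Chemoselective O-acylation of the secondary C1 alcohol in the presence of the far more hindered tertiary C6 alcohol places the Michael acceptor on the face of the six-membered ring where the C10 arm must go.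

**Step 8**
Reactants: 11 (1R,2S,5S,6S)-6-hydroxy-6-methyl-9-oxo-2-(prop-2-en-1-yl)spiro[4.5]decan-1-yl prop-2-enoate
Product: 12 O1-lactone of 3-[(1R,2S,5S,6S,10S)-1,6-dihydroxy-6-methyl-9-oxo-2-(prop-2-en-1-yl)spiro[4.5]decan-10-yl]propanoic acid (seven-membered lactone through O1, C1, C5, C10)
Conditions: KOt-Bu (0.3 equiv), t-BuOH–THF (1:5), 0.005 M, 0 °C
Reagents that add atoms: none
Why: Intramolecular Michael addition (7-endo-trig) under equilibrating enolate conditions, in which only the C10 enolate can reach the acrylate (the C8 enolate would need a nine-membered ring) and the tether forces the new C10–C bond onto the face cis to C1–O, which sets C10 and locks it against epimerisation.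

**Step 9**
Reactants: 12 keto lactone from step 8
Product: 13 O1-lactone of 3-[(1R,2S,5S,6S,9E,10R)-1,6-dihydroxy-9-{1-[methoxy(methyl)amino]-1-oxopropan-2-ylidene}-6-methyl-2-(prop-2-en-1-yl)spiro[4.5]decan-10-yl]propanoic acid
Conditions: 2-(diethoxyphosphoryl)-N-methoxy-N-methylpropanamide (4 equiv), NaH (4 equiv), DME, 0 to 85 °C
Reagents that add atoms: 2-(diethoxyphosphoryl)-N-methoxy-N-methylpropanamide, CCOP(=O)(OCC)C(C)C(=O)N(C)OC
Why: Horner–Wadsworth–Emmons olefination of the ketone (the stabilised phosphonate anion ignores the lactone), in which the bulky Weinreb carboxamide is expected to take the less encumbered side syn to C8H2 so that CH3 lies syn to C10, and the amide serves as an aldehyde equivalent that survives until the last hydride step.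

**Step 10**
Reactants: 13 Weinreb enamide lactone from step 9
Product: 15 O1-lactone of 3-[(1R,2S,5S,6S,9E,10R)-1,6-dihydroxy-9-{1-[methoxy(methyl)amino]-1-oxopropan-2-ylidene}-6-methyl-2-(2-oxoethyl)spiro[4.5]decan-10-yl]propanoic acid, via vicinal diol 14 (not isolated)
Conditions: OsO4 (2 mol %), NaIO4 (4 equiv), 2,6-lutidine, dioxane–H2O (3:1), rt
Reagents that add atoms: sodium periodate, [Na+].[O-]I(=O)(=O)=O; osmium tetroxide, O=[Os](=O)(=O)=O
Why: Lemieux–Johnson oxidative cleavage (dihydroxylation then periodate glycol cleavage) of the terminal alkene, with the tetrasubstituted, electron-poor enamide alkene left untouched.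

**Step 11**
Reactants: 16 6-methylhept-5-en-2-one
Product: 17 6-methylhepta-1,5-dien-2-yl trifluoromethanesulfonate
Conditions: LiN(i-Pr)2, THF, −78 °C; PhNTf2, −78 to 0 °C; aq. NH4Cl
Reagents that add atoms: N-phenylbis(trifluoromethanesulfonimide), O=S(=O)(N(c1ccccc1)S(=O)(=O)C(F)(F)F)C(F)(F)F
Why: Kinetic deprotonation of the methyl ketone at CH3 and O-triflation of the less substituted enolate gives the terminal enol triflate.

**Step 12**
Reactants: 17 6-methylhepta-1,5-dien-2-yl trifluoromethanesulfonate
Product: 18 (2E)-8-methyl-4-methylidenenona-2,7-dienal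
Conditions: acrolein (3 equiv), Pd(OAc)2 (5 mol %), n-Bu4NCl, NaHCO3, DMF, 40 °C
Reagents that add atoms: acrolein, C=CC=O
Why: Mizoroki–Heck vinylation of acrolein under ligand-free phase-transfer conditions (zerovalent palladium formed in situ), where syn insertion and syn β-hydride elimination give the E enal.

**Step 13**
Reactants: 15 aldehyde from step 10; 18 (2E)-8-methyl-4-methylidenenona-2,7-dienal
Product: 19 O1-lactone of 3-[(1R,2S,5S,6S,9E,10R)-1,6-dihydroxy-9-{1-[methoxy(methyl)amino]-1-oxopropan-2-ylidene}-6-methyl-2-[(2E,4E)-10-methyl-6-methylidene-1-oxoundeca-2,4,9-trien-2-yl]spiro[4.5]decan-10-yl]propanoic acid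
Conditions: 18 (3 equiv), piperidine (0.3 equiv), AcOH (0.3 equiv), 4 Å molecular sieves, toluene, 45 °C
Reagents that add atoms: none
Why: Amine-salt-catalysed crossed aldol condensation between the enolisable aldehyde 15 and the non-enolisable dienal 18, in which dehydration to the fully conjugated tetraenal is the sink and gives the E alkene with the chain trans to CHO.

**Step 14**
Reactants: 19 tetraenal lactone from step 13
Product: 20 (2E)-2-[(1R,2S,5S,6S,10R)-1,6-dihydroxy-2-[(2E,4E)-1-hydroxy-10-methyl-6-methylideneundeca-2,4,9-trien-2-yl]-10-(3-hydroxypropyl)-6-methylspiro[4.5]decan-9-ylidene]propanal (CNP0246965.4)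
Conditions: i-Bu2AlH (8 equiv), CH2Cl2, −78 to 0 °C; aq. potassium sodium tartrate (KNaC4H4O6)
Reagents that add atoms: none
Why: Global hydride reduction in which i-Bu2AlH reduces the enal (1,2) to the allylic alcohol, opens the lactone to the C1 alcohol and the 3-hydroxypropyl arm, and converts the Weinreb amide into a chelated hemiaminal that releases the enal only on work-up, so no stereocentre or alkene geometry is touched.

**Compound list**
1 | 2-bromo-4-methoxy-1-methylbenzene | Cc1ccc(OC)cc1Br | starting material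
2 | cyclobutanone | O=C1CCC1 | starting material
3 | (5-methoxy-2-methylphenyl)lithium | Cc1ccc(OC)cc1[Li] | intermediate
4 | 1-(5-methoxy-2-methylphenyl)cyclobutan-1-ol | Cc1ccc(OC)cc1C1(O)CCC1 | intermediate
5 | 1-(5-methoxy-2-methylcyclohexa-1,4-dien-1-yl)cyclobutan-1-ol | CC1=C(C2(O)CCC2)CC(OC)=CC1 | intermediate
6 | 1-[(1S,6S)-3-methoxy-6-methyl-7-oxabicyclo[4.1.0]hept-3-en-1-yl]cyclobutan-1-ol | C[C@]12CC=C(OC)C[C@]1(O2)C3(O)CCC3 | intermediate
7 | (5R,6S)-6-hydroxy-9-methoxy-6-methylspiro[4.5]dec-8-en-1-one | C1CC[C@]2(CC(OC)=CC[C@]2(C)O)C1=O | intermediate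
8 | (2S,5R,6S)-6-hydroxy-9-methoxy-6-methyl-2-(prop-2-en-1-yl)spiro[4.5]dec-8-en-1-one | C=CC[C@@H]1CC[C@]2(CC(OC)=CC[C@]2(C)O)C1=O | intermediate
9 | (1R,2S,5S,6S)-9-methoxy-6-methyl-2-(prop-2-en-1-yl)spiro[4.5]dec-8-ene-1,6-diol | C=CC[C@@H]1CC[C@]2(CC(OC)=CC[C@]2(C)O)[C@@H]1O | intermediate
10 | (1R,2S,5S,6S)-1,6-dihydroxy-6-methyl-2-(prop-2-en-1-yl)spiro[4.5]decan-9-one | C=CC[C@@H]1CC[C@]2(CC(=O)CC[C@]2(C)O)[C@@H]1O | intermediate
11 | (1R,2S,5S,6S)-6-hydroxy-6-methyl-9-oxo-2-(prop-2-en-1-yl)spiro[4.5]decan-1-yl prop-2-enoate | C=CC[C@@H]1CC[C@]2(CC(=O)CC[C@]2(C)O)[C@@H]1OC(=O)C=C | intermediate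
12 | O1-lactone of 3-[(1R,2S,5S,6S,10S)-1,6-dihydroxy-6-methyl-9-oxo-2-(prop-2-en-1-yl)spiro[4.5]decan-10-yl]propanoic acid | C=CC[C@@H]1CC[C@]2([C@H](CCC(=O)O3)C(=O)CC[C@]2(C)O)[C@@H]13 | intermediate
13 | O1-lactone of 3-[(1R,2S,5S,6S,9E,10R)-1,6-dihydroxy-9-{1-[methoxy(methyl)amino]-1-oxopropan-2-ylidene}-6-methyl-2-(prop-2-en-1-yl)spiro[4.5]decan-10-yl]propanoic acid | C=CC[C@@H]1CC[C@]2([C@H](CCC(=O)O3)/C(=C(\C)C(=O)N(C)OC)CC[C@]2(C)O)[C@@H]13 | intermediate
14 | the 2-(2,3-dihydroxypropyl) analogue of 13 (diol carbon unassigned) | OCC(O)C[C@@H]1CC[C@]2([C@H](CCC(=O)O3)/C(=C(\C)C(=O)N(C)OC)CC[C@]2(C)O)[C@@H]13 | intermediate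
15 | the 2-(2-oxoethyl) analogue of 13 | O=CC[C@@H]1CC[C@]2([C@H](CCC(=O)O3)/C(=C(\C)C(=O)N(C)OC)CC[C@]2(C)O)[C@@H]13 | intermediate
16 | 6-methylhept-5-en-2-one | CC(=O)CCC=C(C)C | starting material
17 | 6-methylhepta-1,5-dien-2-yl trifluoromethanesulfonate | C=C(OS(=O)(=O)C(F)(F)F)CCC=C(C)C | intermediate
18 | (2E)-8-methyl-4-methylidenenona-2,7-dienal | O=C/C=C/C(=C)CCC=C(C)C | intermediate
19 | the 2-[(2E,4E)-10-methyl-6-methylidene-1-oxoundeca-2,4,9-trien-2-yl] analogue of 13 | C=C(/C=C/C=C(/C=O)[C@@H]1CC[C@]2([C@H](CCC(=O)O3)/C(=C(\C)C(=O)N(C)OC)CC[C@]2(C)O)[C@@H]13)CCC=C(C)C | intermediate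
20 | (2E)-2-[(1R,2S,5S,6S,10R)-1,6-dihydroxy-2-[(2E,4E)-1-hydroxy-10-methyl-6-methylideneundeca-2,4,9-trien-2-yl]-10-(3-hydroxypropyl)-6-methylspiro[4.5]decan-9-ylidene]propanal | C=C(/C=C/C=C(/CO)[C@@H]1CC[C@]2([C@H](CCCO)/C(=C(\C)C=O)CC[C@]2(C)O)[C@@H]1O)CCC=C(C)C | target

**Total step count:** 14. **Longest linear sequence:** 12 (steps 1–10, 13, 14).

**Steps most likely to fail, with fallbacks**

Step 3. Enantioface selection on a tetrasubstituted alkene of a flat cyclohexadiene, next to a second electron-rich alkene, has no exact precedent and the ee may be low. The fallback sets out from 5. Acid-catalysed exchange of the enol ether with ethane-1,2-diol (PPTS, benzene, rt) gives 1-(8-methyl-1,4-dioxaspiro[4.5]dec-7-en-7-yl)cyclobutan-1-ol F1, which has only one alkene. That alkene is epoxidised with a chiral dioxirane instead of a metal alkoxide (fructose-derived Shi ketone of the appropriate hand, KHSO5, K2CO3 buffer, MeCN–dimethoxymethane, 0 °C) to give the epoxy alcohol ketal F2. BF3·OEt2 ring expansion gives the spiro hydroxy ketone ketal F3, and allylation as in step 5 gives its 2-allyl derivative F4. Me4NBH(OAc)3 reduction with aqueous acid work-up, which also removes the dioxolane, comes back to the route at 10.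

Step 8. The C10 enolate can attack the ester carbonyl through a five-membered transition state (O-to-C acyl transfer) instead of the acrylate terminus, and the seven-membered closure needs the less populated ester conformer. The fallback sets out from 11. IBX (DMSO, 65 °C) dehydrogenates the ketone to the enone acrylate F5, in which only C10 can be enolised. LiN(SiMe3)2 (2.1 equiv, THF, −78 °C, high dilution) then forms the kinetic lithium enolate, which adds to the acrylate at a temperature where ester acyl transfer is slow, giving the enone lactone F6. Conjugate reduction of the C7=C8 enone with [(Ph3P)CuH]6 (benzene, rt), which spares the allyl group and the lactone, comes back to the route at 12.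

Step 9. An α-branched ketone and an α-substituted phosphonate make a tetrasubstituted alkene slowly, and the E:Z ratio is only a steric prediction. The fallback sets out from 12 and replaces the phosphorus reagent by a silicon-based addition–elimination (Peterson olefination): the lithium enolate of N-methoxy-N-methyl-2-(trimethylsilyl)propanamide (LiN(i-Pr)2, THF, −78 °C to rt) is smaller and more nucleophilic, adds to the ketone in preference to the lactone, and the β-silyl alkoxide eliminates in the flask. No new isolable compound is formed (F0), and the sequence comes back to the route at 13. Any minor Z isomer is separated and recycled by photochemical E/Z equilibration.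

**Further compounds**
F1 | step 3 | 1-(8-methyl-1,4-dioxaspiro[4.5]dec-7-en-7-yl)cyclobutan-1-ol | CC1=C(C2(O)CCC2)CC2(CC1)OCCO2
F2 | step 3 | 7,8-epoxide of F1 (epoxy alcohol ketal, same absolute sense as 6) | C[C@]12CCC3(OCCO3)C[C@]1(O2)C4(O)CCC4
F3 | step 3 | (5R,6S)-9,9-(ethane-1,2-diyldioxy)-6-hydroxy-6-methylspiro[4.5]decan-1-one | C1CC[C@]2(CC3(OCCO3)CC[C@]2(C)O)C1=O
F4 | step 3 | (2S,5R,6S)-9,9-(ethane-1,2-diyldioxy)-6-hydroxy-6-methyl-2-(prop-2-en-1-yl)spiro[4.5]decan-1-one | C=CC[C@@H]1CC[C@]2(CC3(OCCO3)CC[C@]2(C)O)C1=O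
F5 | step 8 | (1R,2S,5S,6S)-6-hydroxy-6-methyl-9-oxo-2-(prop-2-en-1-yl)spiro[4.5]dec-7-en-1-yl prop-2-enoate | C=CC[C@@H]1CC[C@]2(CC(=O)C=C[C@]2(C)O)[C@@H]1OC(=O)C=C
F6 | step 8 | O1-lactone of 3-[(1R,2S,5S,6S,10S)-1,6-dihydroxy-6-methyl-9-oxo-2-(prop-2-en-1-yl)spiro[4.5]dec-7-en-10-yl]propanoic acid | C=CC[C@@H]1CC[C@]2([C@H](CCC(=O)O3)C(=O)C=C[C@]2(C)O)[C@@H]13
F0 | step 9 | none | none
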